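**Retrosynthetic overview**
- The target is cut into two molecules of suberosenone: the C3–C12′ bond comes from Michael addition of the C3 dienolate of one molecule to the exo-methylene of the other, and C1′–H from a kinetic protonation.
- Suberosenone comes from a tricyclic cyclopentenone (C3=C4) by α′-aminomethylation at C1, hydrogenation (sets C4) and amine elimination.
- Ring A of that enone is closed by alkyne hydration and intramolecular aldol condensation of an acetonyl arm onto the C4 bridge ketone.
- The bicyclo[3.2.1]octan-8-one (ring B plus the six-membered ring) comes from one chiral-acid-catalysed Michael/aldol α,α′-annulation of 2-propargyl-4,4-dimethylcyclopentanone with crotonaldehyde (sets C9 and C8; C5 follows).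
- Ring order: ring B (purchased) → six-membered ring → ring A → dimerisation.

The enantiomer of TRIP in the new step 2 is chosen so that 5 is formed as drawn; the first run shows the sense of induction.

Locants used throughout (primes = second unit): ring A = C1(=C12H2)–C2(=O)–C3–C4–C9; ring B = C4–C5–C11(Me2)–C10–C9; six-membered ring = C4–C5–C6–C7–C8(Me)–C9.

**Step 1**
Reactants: 1, 3,3-dimethylcyclopentan-1-one; 2, propargyl bromide
Product: 3, rac-4,4-dimethyl-2-(prop-2-yn-1-yl)cyclopentan-1-one
Conditions: LDA (1.05 equiv), THF, −78 °C; then 2 (1.2 equiv), DMPU, −78 → 0 °C
Reagents that add atoms: none (2 is a numbered reactant)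
Why: Kinetic enolate alkylation; LDA removes the α-proton remote from the gem-dimethyl carbon (the other α-CH2 is neopentyl), and the racemic α-stereocentre formed here is erased through the enol in step 2.

**Step 2**
Reactants: 3; 4, (E)-but-2-enal (crotonaldehyde)
Product: 5, 4-hydroxy-2,6,6-trimethyl-1-(prop-2-yn-1-yl)bicyclo[3.2.1]octan-8-one (C9 quaternary with propargyl, C8-methyl on the face opposite the C10–C11 bridge, C5 bridgehead H; C6–OH epimers, inconsequential)
Conditions: TRIP (10 mol %; the antipode that gives 5), 4 (3 equiv), PhMe, 40 °C, 72 h; then p-TsOH·H2O (10 mol %), rt, 2 h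
Reagents that add atoms: none
Why: Proposed new method: enantioselective Brønsted-acid "enol catalysis" Michael/aldol α,α′-annulation of an unactivated α-branched ketone with a β-substituted enal. The phosphoric acid converts racemic 3 into its achiral, more substituted enol (the other α-carbon is neopentyl) and binds the enol O–H and the enal C=O in a closed synclinal transition state, with CHO over the enol oxygen and the β-methyl anti to the enol C=C. This forms C9 and C8 together with the relative configuration of the target. The δ-keto aldehyde then closes from C5, the only remaining enolisable α-carbon, by acid-catalysed aldol, which fixes C5. Closest known chemistry: chiral phosphoric acid enol-catalysed Michael additions of α-branched cyclic ketones to enones, d'Angelo-type chiral-imine Michael additions to crotonates, and the Stork enamine/acrolein α,α′-annulation.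

**Step 3**
Reactants: 5
Product: 6, 2,6,6-trimethyl-1-(prop-2-yn-1-yl)bicyclo[3.2.1]oct-3-en-8-one (C6=C7 alkene)
Conditions: Martin sulfurane (1.5 equiv), CH2Cl2, 0 °C → rt
Reagents that add atoms: none
Why: Alcohol dehydration (E2); elimination can only go toward C7 because C5 is a bridgehead (Bredt), and it removes the aldol oxygen and the undefined C6 centre before any basic step could trigger retro-aldol.

**Step 4**
Reactants: 6
Product: 8, tricyclic dienone: ring A cyclopentenone (C2=O, C3=C4, C1H2) fused at C4–C9 to the bicyclo[3.2.1]octene (C6=C7), formed via 7, the 1-(2-oxopropyl) diketone, not isolated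
Conditions: (i) Ph3PAuNTf2 (2 mol %), MeOH/H2O 10:1, 60 °C; (ii) KOH (3 equiv), 65 °C, same pot
Reagents that add atoms: water, O
Why: Markovnikov alkyne hydration gives methyl ketone 7, then intramolecular aldol condensation; the C4 ketone has no enolisable α-H (C9 quaternary, C5 bridgehead), so only the methyl-ketone enolate can add to C4 and dehydrate to the C3=C4 enone.

**Step 5**
Reactants: 8; 9, Eschenmoser's salt
Product: 10, the C1-(dimethylaminomethyl) derivative of 8 (C1 epimers, inconsequential)
Conditions: LDA (1.2 equiv), THF, −78 °C, 45 min; then 9 (1.5 equiv), −78 → 0 °C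
Reagents that add atoms: Eschenmoser's salt, C=[N+](C)C.[I-]
Why: Mannich reaction of the kinetic α′-enolate; C1 is the only enolisable position (C3 is vinylic, C5 a bridgehead), so the future exo-methylene carbon is placed regiospecifically.

**Step 6**
Reactants: 10
Product: 11, saturated β-amino ketone (C4–H on the six-membered-ring face, C3 syn to the C10–C11 bridge)
Conditions: H2 (1 atm), 10% Pd/C, EtOAc–AcOH (20:1), rt
Reagents that add atoms: none (H2 only)
Why: Heterogeneous hydrogenation of both alkenes; H is expected to add to C4 from the six-membered-ring face because only that mode gives the cis-fused A/B diquinane (the other face leads to a strained trans-bicyclo[3.3.0]octanone), and AcOH keeps the amine protonated so it does not eliminate early.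

**Step 7**
Reactants: 11
Product: 12, suberosenone
Conditions: MeI (5 equiv), MeOH, rt; then sat. aq. NaHCO3/CH2Cl2, rt
Reagents that add atoms: none in the product (MeI only quaternises nitrogen, which leaves as NMe3)
Why: Quaternisation and E1cB (Hofmann-type) β-elimination of the Mannich base unveils the α-methylene ketone without touching any stereocentre.

**Step 8**
Reactants: 12 (donor, 1.0 equiv); 12 (acceptor, 2.0 equiv)
Product: 13, target
Conditions: LiHMDS (1.0 equiv), THF, −78 °C, slow inverse addition of donor 12; then acceptor 12 in THF, −78 °C, 2 h; AcOH (3 equiv) in THF at −78 °C; neutral work-up, excess 12 recovered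
Reagents that add atoms: none
Why: Michael addition of a cross-conjugated lithium dienolate to an α-substituted vinyl ketone (Stork–Ganem-type; the fully substituted product enolate does not propagate). C3 attacks from the convex face of its diquinane, so the new CH2 is cis to H4. C1′ is set by kinetic protonation, expected on the ring-B′ face anti to the axial C8′ methyl, which leaves the CH2 cis to C8′.

**Compound list**
1 | 3,3-dimethylcyclopentan-1-one | O=C1CCC(C)(C)C1 | starting material
2 | propargyl bromide (3-bromoprop-1-yne) | C#CCBr | starting material
3 | rac-4,4-dimethyl-2-(prop-2-yn-1-yl)cyclopentan-1-one | O=C1CC(C)(C)CC1CC#C | intermediate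
4 | (E)-but-2-enal | C/C=C/C=O | starting material
5 | 4-hydroxy-2,6,6-trimethyl-1-(prop-2-yn-1-yl)bicyclo[3.2.1]octan-8-one | O=C1[C@@H]2C(O)C[C@H](C)[C@@]1(CC#C)CC2(C)C | intermediate
6 | 2,6,6-trimethyl-1-(prop-2-yn-1-yl)bicyclo[3.2.1]oct-3-en-8-one | O=C1[C@@H]2C=C[C@H](C)[C@@]1(CC#C)CC2(C)C | intermediate
7 | 2,6,6-trimethyl-1-(2-oxopropyl)bicyclo[3.2.1]oct-3-en-8-one | O=C1[C@@H]2C=C[C@H](C)[C@@]1(CC(C)=O)CC2(C)C | intermediate (not isolated)
8 | tricyclic dienone (C2=O, C3=C4, C6=C7) | O=C1C=C2[C@@H]3C=C[C@H](C)[C@@]2(C1)CC3(C)C | intermediate
9 | Eschenmoser's salt (N,N-dimethylmethyleneiminium iodide) | C=[N+](C)C.[I-] | starting material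
10 | C1-(dimethylaminomethyl) tricyclic dienone | O=C1C=C2[C@@H]3C=C[C@H](C)[C@@]2(C1CN(C)C)CC3(C)C | intermediate
11 | C1-(dimethylaminomethyl) saturated tricyclic ketone | CN(C)CC1C(=O)C[C@H]2[C@@H]3CC[C@H](C)[C@]12CC3(C)C | intermediate
12 | suberosenone | C=C1C(=O)C[C@H]2[C@@H]3CC[C@H](C)[C@]12CC3(C)C | intermediate
13 | target | C=C1C(=O)[C@H](C[C@@H]2C(=O)C[C@H]3[C@@H]4CC[C@H](C)[C@]23CC4(C)C)[C@H]2[C@@H]3CC[C@H](C)[C@]12CC3(C)C | target

**Totals**
Total steps: 8. Longest linear sequence: 8 (the route is linear; step 8 uses two molecules of 12).

**Three steps most likely to fail**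
1. Step 2 (proposed new annulation). Enal oligomerisation, 1,2-addition, or low ee/dr are possible. Fallback with known chemistry: diarylprolinol silyl ether (iminium) catalysed Michael/aldol of methyl 4,4-dimethyl-2-oxocyclopentane-1-carboxylate with crotonaldehyde, a known reaction class for cyclic β-keto esters. The bridgehead ester is then converted to the acetonyl arm (reduce/oxidise to the aldehyde, Wittig with Ph3P=C(OMe)CH3, hydrolysis), at a cost of about three steps.
2. Step 8 (dimerisation). Oligomers may form, and the C1′ configuration rests on a kinetic protonation whose facial preference I could not establish with confidence. By my conformational analysis the target C1′ epimer is probably the less stable one, so base must be avoided after the quench. Fallback: Mukaiyama–Michael addition of the isolated TBS dienol ether of 12 to 12 (cat. TBSOTf, CH2Cl2, −78 °C), isolation of the ring-B′ silyl enol ether, and reagent-controlled protonation with a chiral proton source (matched enantiomer of a BINOL·SnCl4-type Lewis-acid-assisted Brønsted acid).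
3. Step 6 (C4 facial selectivity). Both faces of C3=C4 carry a nearby methyl (axial C8-Me on one, a C11-Me on the other), so the hydrogenation could be unselective. Fallback: dissolving-metal reduction of the enone in 10 (Li, NH3, t-BuOH), where β-protonation under thermodynamic control gives the cis-diquinane, followed by separate hydrogenation of the isolated C6=C7 alkene.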